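**Retrosynthetic overview**
1. Feature: in the furan ring, C2 (bonded to O1 and the aryl group) and C3 (bonded to the methoxy oxygen) together sit at the oxidation level of a 1,2-dicarbonyl, and C3a is ortho to O1 (on C7a) and para to the 6-hydroxyl of a resorcinol ring.
2. Key disconnection: C3-C3a, C3-OMe and O1-C2 are cut together, giving arylglyoxal hydrate 4 (C2-C3), 4-prenylresorcinol 11 (C3a and O1) and methanol 12 (the 3-methoxy group).
3. 4 comes from paeonol 1 by tosylation of the 2'-phenol and Riley oxidation; 11 comes from 4-bromoresorcinol 5 by MOM protection, Br/Li exchange with copper-mediated prenylation, and acetal cleavage.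
4. Ring order: both benzene rings are bought, the prenyl chain is attached to the resorcinol ring first, and the furan ring (the only ring made) closes in the key step as the two arenes are joined; detosylation ends the route.

Key step: step 6

Remark: the target has no stereocentre and no stereogenic double bond (the prenyl alkene carries two identical methyl groups), so it is achiral and "single enantiomer" requires no stereocontrol.

**Step 1**
Reactants: 1 paeonol (2'-hydroxy-4'-methoxyacetophenone)
Product: 2 2-acetyl-5-methoxyphenyl 4-methylbenzenesulfonate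
Conditions: TsCl (1.2 equiv), K2CO3 (2 equiv), acetone, reflux
Reagents that add atoms: p-toluenesulfonyl chloride, Cc1ccc(S(Cl)(=O)=O)cc1
Why: Base-mediated O-sulfonylation of the phenol, in which carbonate breaks the hydrogen bond to the ketone and the phenoxide attacks TsCl, should give an aryl sulfonate that is stable to SeO2 and to acid and keeps this oxygen out of the later ring closure.

**Step 2**
Reactants: 2 2-acetyl-5-methoxyphenyl 4-methylbenzenesulfonate
Product: 4 2-(2,2-dihydroxyacetyl)-5-methoxyphenyl 4-methylbenzenesulfonate (arylglyoxal hydrate), via 2-(4-methoxy-2-tosyloxyphenyl)-2-oxoacetaldehyde 3 (not isolated)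
Conditions: SeO2 (1.5 equiv), 1,4-dioxane/H2O (20:1), 100 °C; hot filtration from selenium, crystallisation from water
Reagents that add atoms: selenium dioxide, O=[Se]=O; water, O
Why: Riley oxidation converts the enolisable methyl of the aryl ketone into the aldehyde while the aryl sulfonate and aryl ether are inert, and glyoxal 3 is hydrated in the aqueous medium and collected as the crystalline gem-diol 4.

**Step 3**
Reactants: 5 4-bromoresorcinol
Product: 6 1-bromo-2,4-bis(methoxymethoxy)benzene
Conditions: MOMCl (2.5 equiv), i-Pr2NEt (3 equiv), CH2Cl2, 0 °C to rt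
Reagents that add atoms: chloromethyl methyl ether, COCCl
Why: Williamson-type O-alkylation of both phenols with the reactive chloromethyl ether under amine base should give the bis-acetal, which tolerates organolithium reagents at −78 °C.

**Step 4**
Reactants: 6 1-bromo-2,4-bis(methoxymethoxy)benzene; 7 prenyl bromide (1-bromo-3-methylbut-2-ene)
Product: 10 2,4-bis(methoxymethoxy)-1-(3-methylbut-2-en-1-yl)benzene, via [2,4-bis(methoxymethoxy)phenyl]lithium 8 (not isolated), via [2,4-bis(methoxymethoxy)phenyl]copper 9 (not isolated)
Conditions: n-BuLi (1.05 equiv), THF, −78 °C; CuBr·SMe2 (1.0 equiv), −78 to −40 °C; 7 (1.3 equiv), −40 to 0 °C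
Reagents that add atoms: prenyl bromide (7), CC(C)=CCBr
Why: Bromine-lithium exchange at −78 °C outruns deprotonation and gives aryllithium 8, transmetalation to arylcopper 9 tempers its basicity, and copper-mediated allylic substitution on prenyl bromide should occur at the unhindered primary carbon (SN2 rather than SN2' at the tertiary carbon), so the linear prenyl group is attached.

**Step 5**
Reactants: 10 2,4-bis(methoxymethoxy)-1-(3-methylbut-2-en-1-yl)benzene
Product: 11 4-(3-methylbut-2-en-1-yl)benzene-1,3-diol (4-prenylresorcinol)
Conditions: HCl (3 M aq., 2 equiv), MeOH, 40 °C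
Reagents that add atoms: none
Why: Acid-catalysed transacetalisation to methanol (MOM ether cleavage) frees both phenols and traps the methoxymethyl cation as dimethoxymethane, and dilute acid levelled by methanol at 40 °C should be too weak to protonate the trisubstituted alkene and close the ortho-prenylphenol to a chroman.

**Step 6**
Reactants: 4 2-(2,2-dihydroxyacetyl)-5-methoxyphenyl 4-methylbenzenesulfonate; 11 4-prenylresorcinol; 12 methanol
Product: 16 2-[6-hydroxy-3-methoxy-5-(3-methylbut-2-en-1-yl)-1-benzofuran-2-yl]-5-methoxyphenyl 4-methylbenzenesulfonate, via 2-(2-hydroxy-2-methoxyacetyl)-5-methoxyphenyl 4-methylbenzenesulfonate 13 (not isolated), via 2-{2-[2,4-dihydroxy-5-(3-methylbut-2-en-1-yl)phenyl]-2-methoxyacetyl}-5-methoxyphenyl 4-methylbenzenesulfonate 14 (not isolated), via 2-[2,6-dihydroxy-3-methoxy-5-(3-methylbut-2-en-1-yl)-2,3-dihydro-1-benzofuran-2-yl]-5-methoxyphenyl 4-methylbenzenesulfonate 15 (not isolated)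
Conditions: 4 (1.2 equiv), 11 (1.0 equiv), (±)-CSA (20 mol %), dry MeOH (0.05 M), rt to 45 °C; then 3 Å MS, 55 °C
Reagents that add atoms: methanol (12), CO
Why: Proposed new method: in acidic methanol hydrate 4 exchanges to the methyl hemiacetal 13, whose protonated aldehyde or acyl oxocarbenium form is attacked by the carbon of 11 that is ortho to one hydroxyl and para to the other, and the benzylic oxygen of the adduct equilibrates to methoxy through the cation stabilised by the para hydroxyl to give racemic α-methoxy ketone 14; the ortho hydroxyl then adds to the aryl ketone to give hemiketal 15, which loses water to a C2 oxocarbenium ion and then the C3 proton, the aromatic furan being the irreversible sink. The closest known reaction type is the acid-catalysed three-component condensation of arylglyoxals and phenols with sulfonamides, 1,3-dicarbonyl compounds or a second phenol, which gives 2-aryl-3-substituted benzofurans; methanol as the third partner and a prenylated resorcinol as the phenol are the untested extensions. The furan ring closes by 5-exo-trig addition of the phenol oxygen to the ketone carbon, followed by dehydration. The sp3 centres formed at C3 and C2 on the way are uncontrolled and are erased on aromatisation, so no stereocentre has to be set. The selectivities needed are secured by the substrates: the aldehyde carbon of the glyoxal is the more electrophilic carbonyl and becomes C3, the prenyl group blocks the other position para to a hydroxyl and crowding disfavours the carbon between the two hydroxyls of 11, the tosylate leaves the resorcinol hydroxyl as the only oxygen able to close on the ketone, and only the benzylic C3 oxygen exchanges with methanol, so the 6-hydroxyl stays free. Methanol as solvent with a slight excess of 4 outcompetes a second molecule of 11, the sieves are added only after the C-C bond has formed so that the aldehyde is not drained into its dimethyl acetal, and a sulfonic acid levelled by methanol at 45-55 °C is of the strength the ortho-prenylphenol already meets in step 5.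

**Step 7**
Reactants: 16 2'-O-tosyl derivative of the target
Product: 17 2-(2-hydroxy-4-methoxyphenyl)-3-methoxy-5-(3-methylbut-2-en-1-yl)-1-benzofuran-6-ol
Conditions: KOH (6 equiv), degassed 1,4-dioxane/H2O (1:1), 80 °C, Ar; then 1 M HCl to pH 5
Reagents that add atoms: none
Why: Alkaline hydrolysis of the aryl sulfonate proceeds by hydroxide attack at sulfur with loss of the phenoxide (S-O cleavage), the alcohol-free medium avoids an alkyl tosylate that could alkylate the phenoxides, and the prenyl group, the 3-methoxyfuran and the aryl methyl ether are inert to base.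

**Compound list**
1 | paeonol (2'-hydroxy-4'-methoxyacetophenone) | CC(=O)c1ccc(OC)cc1O | starting material
2 | 2-acetyl-5-methoxyphenyl 4-methylbenzenesulfonate | CC(=O)c1ccc(OC)cc1OS(=O)(=O)c1ccc(C)cc1 | intermediate
3 | 2-(4-methoxy-2-tosyloxyphenyl)-2-oxoacetaldehyde (free glyoxal, not isolated) | O=CC(=O)c1ccc(OC)cc1OS(=O)(=O)c1ccc(C)cc1 | intermediate
4 | 2-(2,2-dihydroxyacetyl)-5-methoxyphenyl 4-methylbenzenesulfonate (glyoxal hydrate) | OC(O)C(=O)c1ccc(OC)cc1OS(=O)(=O)c1ccc(C)cc1 | intermediate
5 | 4-bromoresorcinol | Oc1ccc(Br)c(O)c1 | starting material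
6 | 1-bromo-2,4-bis(methoxymethoxy)benzene | COCOc1ccc(Br)c(OCOC)c1 | intermediate
7 | prenyl bromide (1-bromo-3-methylbut-2-ene) | CC(C)=CCBr | starting material
8 | [2,4-bis(methoxymethoxy)phenyl]lithium (not isolated) | [Li]c1ccc(OCOC)cc1OCOC | intermediate
9 | [2,4-bis(methoxymethoxy)phenyl]copper (not isolated) | [Cu]c1ccc(OCOC)cc1OCOC | intermediate
10 | 2,4-bis(methoxymethoxy)-1-(3-methylbut-2-en-1-yl)benzene | COCOc1ccc(CC=C(C)C)c(OCOC)c1 | intermediate
11 | 4-(3-methylbut-2-en-1-yl)benzene-1,3-diol (4-prenylresorcinol) | CC(C)=CCc1ccc(O)cc1O | intermediate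
12 | methanol | CO | starting material
13 | 2-(2-hydroxy-2-methoxyacetyl)-5-methoxyphenyl 4-methylbenzenesulfonate (racemic methyl hemiacetal, not isolated) | COC(O)C(=O)c1ccc(OC)cc1OS(=O)(=O)c1ccc(C)cc1 | intermediate
14 | 2-{2-[2,4-dihydroxy-5-(3-methylbut-2-en-1-yl)phenyl]-2-methoxyacetyl}-5-methoxyphenyl 4-methylbenzenesulfonate (racemic α-methoxy ketone, not isolated) | COC(C(=O)c1ccc(OC)cc1OS(=O)(=O)c1ccc(C)cc1)c1cc(CC=C(C)C)c(O)cc1O | intermediate
15 | 2-[2,6-dihydroxy-3-methoxy-5-(3-methylbut-2-en-1-yl)-2,3-dihydro-1-benzofuran-2-yl]-5-methoxyphenyl 4-methylbenzenesulfonate (hemiketal, mixture of racemic diastereomers, not isolated) | COC1c2cc(CC=C(C)C)c(O)cc2OC1(O)c1ccc(OC)cc1OS(=O)(=O)c1ccc(C)cc1 | intermediate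
16 | 2-[6-hydroxy-3-methoxy-5-(3-methylbut-2-en-1-yl)-1-benzofuran-2-yl]-5-methoxyphenyl 4-methylbenzenesulfonate | COc1ccc(-c2oc3cc(O)c(CC=C(C)C)cc3c2OC)c(OS(=O)(=O)c2ccc(C)cc2)c1 | intermediate
17 | 2-(2-hydroxy-4-methoxyphenyl)-3-methoxy-5-(3-methylbut-2-en-1-yl)-1-benzofuran-6-ol | COc1ccc(-c2oc3cc(O)c(CC=C(C)C)cc3c2OC)c(O)c1 | target

**Totals**
Total step count: 7. Longest linear sequence: 5 steps (steps 3, 4, 5, 6, 7, from 4-bromoresorcinol); the paeonol branch is 2 steps before the convergent key step.

**Steps most likely to fail**

1. Step 6 (proposed new method). The benzylic cation may be intercepted by a second molecule of the resorcinol instead of methanol, the aldehyde may drain into its dimethyl acetal before C-C bond formation, or the acid may close the ortho-prenylphenol onto its alkene. The fallback uses known chemistry and sets out from 4 and 11. The C-C bond is made first, without methanol or acid, by the known amine-catalysed hydroxyalkylation of an electron-rich phenol by an arylglyoxal hydrate (Et3N 10 mol %, MeCN or EtOH/H2O, rt), and the racemic α-hydroxy ketone 2-{2-[2,4-dihydroxy-5-(3-methylbut-2-en-1-yl)phenyl]-2-hydroxyacetyl}-5-methoxyphenyl 4-methylbenzenesulfonate F1 is isolated. F1 is then dissolved in methanol with CSA at rt, which exchanges the benzylic hydroxyl for methoxy (known solvolysis of a para-hydroxybenzylic alcohol) to give 14. Warming with trimethyl orthoformate completes the known acid cyclodehydration of the 2-hydroxybenzyl aryl ketone, and the fallback comes back to the route at 16.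

2. Step 5. Under acid the free ortho hydroxyl may add to the prenyl alkene (2,2-dimethylchroman formation), or the released methoxymethyl cation may alkylate the electron-rich ring. The fallback sets out from 5 and replaces acid-labile by fluoride-labile protection. 5 with SEMCl and i-Pr2NEt in CH2Cl2 should give 1-bromo-2,4-bis{[2-(trimethylsilyl)ethoxy]methoxy}benzene F2. Bromine-lithium exchange (n-BuLi, THF, −78 °C) gives (2,4-bis{[2-(trimethylsilyl)ethoxy]methoxy}phenyl)lithium F3, transmetalation with CuBr·SMe2 gives (2,4-bis{[2-(trimethylsilyl)ethoxy]methoxy}phenyl)copper F4, and prenyl bromide 7 then gives 1-(3-methylbut-2-en-1-yl)-2,4-bis{[2-(trimethylsilyl)ethoxy]methoxy}benzene F5. Cleavage with TBAF in DMPU at 80 °C (no acid) comes back to the route at 11.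

3. Step 4. The aryl-metal may attack prenyl bromide in the SN2' sense (1,1-dimethylallyl isomer), be protonated to the debrominated arene, or homocouple. The fallback sets out from 6 and replaces the organolithium/copper sequence by a palladium-catalysed Suzuki-Miyaura coupling with prenylboronic acid pinacol ester, using a bulky biarylphosphine ligand chosen for α-selectivity (K3PO4, THF/H2O, 40-70 °C). It comes back to the route directly at 10 and makes no new compound.

**Further compounds**
F1 | step 6 | 2-{2-[2,4-dihydroxy-5-(3-methylbut-2-en-1-yl)phenyl]-2-hydroxyacetyl}-5-methoxyphenyl 4-methylbenzenesulfonate (racemic) | OC(C(=O)c1ccc(OC)cc1OS(=O)(=O)c1ccc(C)cc1)c1cc(CC=C(C)C)c(O)cc1O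
F2 | step 5 | 1-bromo-2,4-bis{[2-(trimethylsilyl)ethoxy]methoxy}benzene | C[Si](C)(C)CCOCOc1ccc(Br)c(OCOCC[Si](C)(C)C)c1
F3 | step 5 | (2,4-bis{[2-(trimethylsilyl)ethoxy]methoxy}phenyl)lithium | [Li]c1ccc(OCOCC[Si](C)(C)C)cc1OCOCC[Si](C)(C)C
F4 | step 5 | (2,4-bis{[2-(trimethylsilyl)ethoxy]methoxy}phenyl)copper | [Cu]c1ccc(OCOCC[Si](C)(C)C)cc1OCOCC[Si](C)(C)C
F5 | step 5 | 1-(3-methylbut-2-en-1-yl)-2,4-bis{[2-(trimethylsilyl)ethoxy]methoxy}benzene | C[Si](C)(C)CCOCOc1ccc(CC=C(C)C)c(OCOCC[Si](C)(C)C)c1
F0 | step 4 | none | none
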